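**Plan**

- Retrosynthetic cuts: the butenolide–diene bond C16–C4′ (Suzuki), C15=C16 (boron-Wittig), C12–C13 (B-alkyl Suzuki), then ring B at C8=C9 together with C11=C12 (ring-closing enyne metathesis), then C9–C10 (Eschenmoser–Claisen), back to β-damascone.
- Enabling feature: ring B is a 2-methylcyclohex-1-ene whose second olefinic carbon C9 is bonded to quaternary C10 and carries the two-carbon arm C11–C12. With that arm as a vinyl group it is a 1-vinyl-2-methylcyclohexene, the exo enyne-metathesis product of a C10 ethynyl group (C9≡C11) and a C8 isopropenyl group on ring A.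
- Forward order: ring A with C6–C8 and the C8 methyl comes intact from β-damascone; the butenolide ring is bought preformed as 4-bromofuran-2(5H)-one; ring B is closed last, on the monocycle; the C9 vinyl group is then hydroborated and coupled outward.
- Stereochemistry: CBS reduction sets a C6 carbinol, the suprafacial Claisen shift trades it for quaternary C10, and amide-directed hydrogenation sets C5–H trans to the C10 methyl. The C13=C14 geometry comes from trans-hydroalumination/iodination plus stereoretentive coupling, and C15=C16 from the boron-Wittig step.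

Key step: step 10

Assumption: locants follow drimane numbering for the decalin (C1–C10; C8 carries the olefinic methyl, C9 the side chain), and the side chain is numbered C11–C16 outward from C9 (C13 bears the CH2OH group, C16 is bonded to C4′ of the furanone).

**Route**

Step 1
Reactants: 1 β-damascone, (2E)-1-(2,6,6-trimethylcyclohex-1-en-1-yl)but-2-en-1-one
Product: 2 1-(2,6,6-trimethylcyclohex-1-en-1-yl)butane-1,3-dione
Conditions: Na2PdCl4 (20 mol %), t-BuOOH (1.5 equiv), AcOH/H2O 1:1, 50 °C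
Reagents that add atoms: tert-butyl hydroperoxide, CC(C)(C)OO
Why: Tsuji–Wacker oxidation of an enone, in which oxypalladation at the β-carbon (C8) of the crotonyl unit and β-hydride elimination give the 1,3-diketone, while the tetrasubstituted ring olefin is too hindered to coordinate palladium.

Step 2
Reactants: 2 1-(2,6,6-trimethylcyclohex-1-en-1-yl)butane-1,3-dione
Product: 3 2-(2-methyl-1,3-dioxolan-2-yl)-1-(2,6,6-trimethylcyclohex-1-en-1-yl)ethan-1-one
Conditions: ethylene glycol (1.2 equiv), PPTS (cat.), benzene, reflux, Dean–Stark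
Reagents that add atoms: ethylene glycol, OCCO
Why: Acid-catalysed ketalisation should occur only at the acetyl carbonyl (C8), because the C6 carbonyl is shielded on both sides by the C4 gem-dimethyl and C10 methyl groups of the cyclohexenyl ring.

Step 3
Reactants: 3 2-(2-methyl-1,3-dioxolan-2-yl)-1-(2,6,6-trimethylcyclohex-1-en-1-yl)ethan-1-one
Product: 4 (1R)-2-(2-methyl-1,3-dioxolan-2-yl)-1-(2,6,6-trimethylcyclohex-1-en-1-yl)ethan-1-ol
Conditions: (S)-2-methyl-CBS-oxazaborolidine (20 mol %), BH3·SMe2 (0.7 equiv), THF, −20 °C to 0 °C; aqueous NH4Cl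
Reagents that add atoms: none
Why: Corey–Bakshi–Shibata reduction, in which the trimethylcyclohexenyl group acts as the large substituent and the CH2 group as the small one, so that by analogy with aryl alkyl ketones the (S)-catalyst should give the (R)-carbinol at C6.

Step 4
Reactants: 4 (1R)-2-(2-methyl-1,3-dioxolan-2-yl)-1-(2,6,6-trimethylcyclohex-1-en-1-yl)ethan-1-ol
Product: 6 2-[(1R,2E)-1,3,3-trimethyl-2-[2-(2-methyl-1,3-dioxolan-2-yl)ethylidene]cyclohexyl]-N,N-dimethylacetamide, via ketene N,O-acetal 5 (not isolated)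
Conditions: MeC(OMe)2NMe2 (5 equiv), xylene, 140 °C
Reagents that add atoms: N,N-dimethylacetamide dimethyl acetal, COC(C)(OC)N(C)C
Why: Eschenmoser–Claisen rearrangement, in which the ketene N,O-acetal undergoes a suprafacial [3,3] shift with the C6 substituent pseudo-equatorial (the pseudo-axial alternative clashes with the C10 methyl) and forms the C9–C10 bond on the face of the departing C6–O bond, so that the (R)-C6 centre is traded for the quaternary C10 centre and an (E)-ethylidene; Claisen shifts onto this tetrasubstituted cyclogeranyl olefin type are known.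

Step 5
Reactants: 6 2-[(1R,2E)-1,3,3-trimethyl-2-[2-(2-methyl-1,3-dioxolan-2-yl)ethylidene]cyclohexyl]-N,N-dimethylacetamide
Product: 7 2-[(1R,2S)-1,3,3-trimethyl-2-[2-(2-methyl-1,3-dioxolan-2-yl)ethyl]cyclohexyl]-N,N-dimethylacetamide
Conditions: [Ir(cod)(PCy3)(py)]PF6 (10 mol %), H2 (1–4 atm), CH2Cl2, rt
Reagents that add atoms: none
Why: Amide-directed hydrogenation, in which the amide carbonyl on the C10 arm binds iridium and delivers H2 to the face of the exocyclic C5=C6 olefin cis to that arm, so that C5–H ends up cis to the acetamide arm and trans to the C10 methyl.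

Step 6
Reactants: 7 2-[(1R,2S)-1,3,3-trimethyl-2-[2-(2-methyl-1,3-dioxolan-2-yl)ethyl]cyclohexyl]-N,N-dimethylacetamide
Product: 8 2-[(1R,2S)-1,3,3-trimethyl-2-[2-(2-methyl-1,3-dioxolan-2-yl)ethyl]cyclohexyl]acetaldehyde
Conditions: Cp2Zr(H)Cl (1.8 equiv), THF, rt; aqueous work-up
Reagents that add atoms: none
Why: Hydrozirconation of the tertiary amide carbonyl gives a zirconium-bound hemiaminal that is not reduced further and releases the aldehyde on aqueous work-up (amide-to-aldehyde reduction with Cp2Zr(H)Cl), leaving the ketal untouched.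

Step 7
Reactants: 8 2-[(1R,2S)-1,3,3-trimethyl-2-[2-(2-methyl-1,3-dioxolan-2-yl)ethyl]cyclohexyl]acetaldehyde
Product: 10 2-{2-[(1S,2S)-2-ethynyl-2,6,6-trimethylcyclohexyl]ethyl}-2-methyl-1,3-dioxolane, via (E)-alkenyl nonaflate 9 (not isolated)
Conditions: C4F9SO2F (1.3 equiv), phosphazene base P2-Et (2.5 equiv), DMF, −20 °C to rt
Reagents that add atoms: none
Why: One-pot enol sulfonate formation and elimination, in which the phosphazene base enolises the aldehyde, the sulfonyl fluoride traps the enolate on oxygen and base-induced loss of nonaflate gives the terminal alkyne, without affecting the quaternary C10 or the ketal.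

Step 8
Reactants: 10 2-{2-[(1S,2S)-2-ethynyl-2,6,6-trimethylcyclohexyl]ethyl}-2-methyl-1,3-dioxolane
Product: 11 4-[(1S,2S)-2-ethynyl-2,6,6-trimethylcyclohexyl]butan-2-one
Conditions: 2 M aq. HCl, THF, rt
Reagents that add atoms: water, O
Why: Acid-catalysed ketal hydrolysis, in which neither stereocentre is alpha to the liberated ketone and the terminal alkyne is inert to dilute aqueous acid.

Step 9
Reactants: 11 4-[(1S,2S)-2-ethynyl-2,6,6-trimethylcyclohexyl]butan-2-one
Product: 12 (1S,2S)-1-ethynyl-1,3,3-trimethyl-2-(3-methylbut-3-en-1-yl)cyclohexane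
Conditions: Ph3PCH3Br (3 equiv), KOtBu (2.8 equiv), THF, 0 °C to rt
Reagents that add atoms: methyltriphenylphosphonium bromide, C[P+](c1ccccc1)(c1ccccc1)c1ccccc1.[Br-]
Why: Wittig methylenation of an unhindered methyl ketone, with an excess of ylide covering any reversible deprotonation of the alkyne C–H.

Step 10
Reactants: 12 (1S,2S)-1-ethynyl-1,3,3-trimethyl-2-(3-methylbut-3-en-1-yl)cyclohexane
Product: 13 (4aS,8aS)-1-ethenyl-2,5,5,8a-tetramethyl-3,4,4a,5,6,7,8,8a-octahydronaphthalene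
Conditions: second-generation Grubbs catalyst RuCl2(=CHPh)(H2IMes)(PCy3) (10 mol %), ethylene (1 atm), toluene, 80 °C
Reagents that add atoms: none
Why: Ring-closing enyne metathesis, in which the ruthenium methylidene adds to the terminal alkyne to give the vinylcarbene Ru=C9(C10)–CH=CH2, which closes onto the C8 isopropenyl olefin by [2+2]/retro-[2+2] and releases the methylidene again (the ene-first sequence through Ru=C8 converges on the same diene). The closest known reaction type is the exo ring-closing metathesis of 1,7-enynes that carry a terminal alkyne and a 1,1-disubstituted olefin, giving 1-vinyl-2-methylcyclohexenes under ethylene. Ring B is closed in the 6-exo mode: the C8=C9 bond is formed, both alkyne carbons are kept, and C11=C12 is left as the exocyclic vinyl group. No stereocentre is formed; C5 and C10 are set beforehand and cannot epimerise, and their trans-disposed equatorial arms on ring A give the trans-fused decalin. The step needs exo (six-membered) over endo (seven-membered) closure and ring closure over mere alkyne–ethylene cross-metathesis; the 1,7-spacing and the gem-disubstituted propargylic C10 favour this, and ethylene only keeps the methylidene carrier alive without net uptake. The tetrasubstituted C8=C9 olefin is thereby placed without any possibility of positional isomers.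

Step 11
Reactants: 14 but-2-yne-1,4-diol
Product: 15 4-{[tert-butyl(dimethyl)silyl]oxy}but-2-yn-1-ol
Conditions: NaH (1.0 equiv), THF, 0 °C to rt; then TBSCl (1.0 equiv)
Reagents that add atoms: tert-butyldimethylsilyl chloride, CC(C)(C)[Si](C)(C)Cl
Why: Monosilylation of a symmetric diol through its sparingly soluble monosodium alkoxide, which should stop at the mono ether.

Step 12
Reactants: 15 4-{[tert-butyl(dimethyl)silyl]oxy}but-2-yn-1-ol
Product: 17 (2Z)-4-{[tert-butyl(dimethyl)silyl]oxy}-3-iodobut-2-en-1-ol, via cyclic vinylalanate 16 (not isolated)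
Conditions: NaAlH2(OCH2CH2OMe)2 (1.1 equiv), THF, 0 °C to rt; then I2 (1.2 equiv), −78 °C to 0 °C
Reagents that add atoms: iodine, II
Why: Hydroxyl-directed trans-hydroalumination, in which the alkoxyaluminium hydride delivers hydride to the proximal alkyne carbon to form the five-membered vinylalanate, and iodinolysis of the C–Al bond with retention gives the (Z)-iodo allylic alcohol that fixes the future C13=C14 geometry.

Step 13
Reactants: 13 (4aS,8aS)-1-ethenyl-2,5,5,8a-tetramethyl-3,4,4a,5,6,7,8,8a-octahydronaphthalene; 17 (2Z)-4-{[tert-butyl(dimethyl)silyl]oxy}-3-iodobut-2-en-1-ol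
Product: 19 (2E)-3-({[tert-butyl(dimethyl)silyl]oxy}methyl)-5-[(4aS,8aS)-2,5,5,8a-tetramethyl-3,4,4a,5,6,7,8,8a-octahydronaphthalen-1-yl]pent-2-en-1-ol, via B-alkyl-9-BBN 18 (not isolated)
Conditions: 9-BBN (1.2 equiv), THF, 0 °C to rt; then 17, Pd(dppf)Cl2 (5 mol %), AsPh3 (10 mol %), Cs2CO3 (3 equiv), DMF/H2O, rt
Reagents that add atoms: none
Why: 9-BBN adds anti-Markovnikov to the monosubstituted C11=C12 vinyl group only (the tetrasubstituted C8=C9 is inert), and the B-alkyl Suzuki–Miyaura coupling with the vinyl iodide proceeds with retention, so that C12 ends up cis to C14–C15 as the target requires.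

Step 14
Reactants: 19 (2E)-3-({[tert-butyl(dimethyl)silyl]oxy}methyl)-5-[(4aS,8aS)-2,5,5,8a-tetramethyl-3,4,4a,5,6,7,8,8a-octahydronaphthalen-1-yl]pent-2-en-1-ol
Product: 20 (2E)-3-({[tert-butyl(dimethyl)silyl]oxy}methyl)-5-[(4aS,8aS)-2,5,5,8a-tetramethyl-3,4,4a,5,6,7,8,8a-octahydronaphthalen-1-yl]pent-2-enal
Conditions: MnO2 (20 equiv), CH2Cl2, rt
Reagents that add atoms: none
Why: MnO2 oxidises the primary allylic alcohol to the enal under neutral conditions, which should avoid olefin isomerisation and silyl loss.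

Step 15
Reactants: 20 (2E)-3-({[tert-butyl(dimethyl)silyl]oxy}methyl)-5-[(4aS,8aS)-2,5,5,8a-tetramethyl-3,4,4a,5,6,7,8,8a-octahydronaphthalen-1-yl]pent-2-enal
Product: 21 2-[(1E,3E)-4-({[tert-butyl(dimethyl)silyl]oxy}methyl)-6-[(4aS,8aS)-2,5,5,8a-tetramethyl-3,4,4a,5,6,7,8,8a-octahydronaphthalen-1-yl]hexa-1,3-dien-1-yl]-4,4,5,5-tetramethyl-1,3,2-dioxaborolane
Conditions: CH2(Bpin)2 (1.3 equiv), LiTMP (1.2 equiv, from 2,2,6,6-tetramethylpiperidine and n-BuLi), THF, 0 °C; then 20, −78 °C to rt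
Reagents that add atoms: bis[(pinacolato)boryl]methane, C(B1OC(C)(C)C(C)(C)O1)B1OC(C)(C)C(C)(C)O1
Why: Boron-Wittig olefination, in which the lithiated geminal bis(boronate) adds 1,2 to the enal and syn-elimination of the boron alkoxide gives the (E)-alkenyl boronate, setting the C15=C16 geometry.

Step 16
Reactants: 21 2-[(1E,3E)-4-({[tert-butyl(dimethyl)silyl]oxy}methyl)-6-[(4aS,8aS)-2,5,5,8a-tetramethyl-3,4,4a,5,6,7,8,8a-octahydronaphthalen-1-yl]hexa-1,3-dien-1-yl]-4,4,5,5-tetramethyl-1,3,2-dioxaborolane; 22 4-bromofuran-2(5H)-one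
Product: 23 4-[(1E,3E)-4-({[tert-butyl(dimethyl)silyl]oxy}methyl)-6-[(4aS,8aS)-2,5,5,8a-tetramethyl-3,4,4a,5,6,7,8,8a-octahydronaphthalen-1-yl]hexa-1,3-dien-1-yl]furan-2(5H)-one
Conditions: Pd(dppf)Cl2 (5 mol %), K3PO4 (3 equiv), THF/H2O 10:1, rt to 40 °C
Reagents that add atoms: none
Why: Suzuki–Miyaura coupling of the dienyl boronate with the vinylogous acyl bromide, whose fast oxidative addition allows a mild phosphate base, attaches the preformed butenolide with retention of the (E)-geometry.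

Step 17
Reactants: 23 4-[(1E,3E)-4-({[tert-butyl(dimethyl)silyl]oxy}methyl)-6-[(4aS,8aS)-2,5,5,8a-tetramethyl-3,4,4a,5,6,7,8,8a-octahydronaphthalen-1-yl]hexa-1,3-dien-1-yl]furan-2(5H)-one
Product: 24 4-[(1E,3E)-4-(hydroxymethyl)-6-[(4aS,8aS)-2,5,5,8a-tetramethyl-3,4,4a,5,6,7,8,8a-octahydronaphthalen-1-yl]hexa-1,3-dien-1-yl]furan-2(5H)-one (CNP0232848.5)
Conditions: HF·pyridine, pyridine, THF, 0 °C to rt
Reagents that add atoms: none
Why: Fluoride-mediated cleavage of the primary silyl ether under buffered conditions that should leave the butenolide and the dienyl allylic alcohol intact.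

**Compound list**

1 | β-damascone, (2E)-1-(2,6,6-trimethylcyclohex-1-en-1-yl)but-2-en-1-one | C/C=C/C(=O)C1=C(C)CCCC1(C)C | starting material
2 | 1-(2,6,6-trimethylcyclohex-1-en-1-yl)butane-1,3-dione | CC(=O)CC(=O)C1=C(C)CCCC1(C)C | intermediate
3 | 2-(2-methyl-1,3-dioxolan-2-yl)-1-(2,6,6-trimethylcyclohex-1-en-1-yl)ethan-1-one | CC1(CC(=O)C2=C(C)CCCC2(C)C)OCCO1 | intermediate
4 | (1R)-2-(2-methyl-1,3-dioxolan-2-yl)-1-(2,6,6-trimethylcyclohex-1-en-1-yl)ethan-1-ol | O[C@H](CC1(C)OCCO1)C1=C(C)CCCC1(C)C | intermediate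
5 | ketene N,O-acetal, N,N-dimethyl-1-{[(1R)-2-(2-methyl-1,3-dioxolan-2-yl)-1-(2,6,6-trimethylcyclohex-1-en-1-yl)ethyl]oxy}ethen-1-amine | C=C(N(C)C)O[C@H](CC1(C)OCCO1)C1=C(C)CCCC1(C)C | intermediate
6 | 2-[(1R,2E)-1,3,3-trimethyl-2-[2-(2-methyl-1,3-dioxolan-2-yl)ethylidene]cyclohexyl]-N,N-dimethylacetamide | CN(C)C(=O)C[C@@]1(C)CCCC(C)(C)/C1=C\CC2(C)OCCO2 | intermediate
7 | 2-[(1R,2S)-1,3,3-trimethyl-2-[2-(2-methyl-1,3-dioxolan-2-yl)ethyl]cyclohexyl]-N,N-dimethylacetamide | CN(C)C(=O)C[C@@]1(C)CCCC(C)(C)[C@@H]1CCC2(C)OCCO2 | intermediate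
8 | 2-[(1R,2S)-1,3,3-trimethyl-2-[2-(2-methyl-1,3-dioxolan-2-yl)ethyl]cyclohexyl]acetaldehyde | O=CC[C@@]1(C)CCCC(C)(C)[C@@H]1CCC2(C)OCCO2 | intermediate
9 | (E)-2-[(1S,2S)-1,3,3-trimethyl-2-[2-(2-methyl-1,3-dioxolan-2-yl)ethyl]cyclohexyl]ethenyl nonafluorobutane-1-sulfonate | FC(F)(F)C(F)(F)C(F)(F)C(F)(F)S(=O)(=O)O/C=C/[C@@]1(C)CCCC(C)(C)[C@@H]1CCC2(C)OCCO2 | intermediate
10 | 2-{2-[(1S,2S)-2-ethynyl-2,6,6-trimethylcyclohexyl]ethyl}-2-methyl-1,3-dioxolane | C#C[C@@]1(C)CCCC(C)(C)[C@@H]1CCC2(C)OCCO2 | intermediate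
11 | 4-[(1S,2S)-2-ethynyl-2,6,6-trimethylcyclohexyl]butan-2-one | C#C[C@@]1(C)CCCC(C)(C)[C@@H]1CCC(C)=O | intermediate
12 | (1S,2S)-1-ethynyl-1,3,3-trimethyl-2-(3-methylbut-3-en-1-yl)cyclohexane | C#C[C@@]1(C)CCCC(C)(C)[C@@H]1CCC(C)=C | intermediate
13 | (4aS,8aS)-1-ethenyl-2,5,5,8a-tetramethyl-3,4,4a,5,6,7,8,8a-octahydronaphthalene | CC1=C(C=C)[C@@]2(C)CCCC(C)(C)[C@@H]2CC1 | intermediate
14 | but-2-yne-1,4-diol | OCC#CCO | starting material
15 | 4-{[tert-butyl(dimethyl)silyl]oxy}but-2-yn-1-ol | OCC#CCO[Si](C)(C)C(C)(C)C | intermediate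
16 | cyclic vinylalanate, sodium 2,2-bis(2-methoxyethoxy)-3-({[tert-butyl(dimethyl)silyl]oxy}methyl)-2,5-dihydro-1,2-oxaluminol-2-uide | [Na+].COCCO[Al-]1(OCCOC)OCC=C1CO[Si](C)(C)C(C)(C)C | intermediate
17 | (2Z)-4-{[tert-butyl(dimethyl)silyl]oxy}-3-iodobut-2-en-1-ol | OC/C=C(\I)CO[Si](C)(C)C(C)(C)C | intermediate
18 | 9-{2-[(4aS,8aS)-2,5,5,8a-tetramethyl-3,4,4a,5,6,7,8,8a-octahydronaphthalen-1-yl]ethyl}-9-borabicyclo[3.3.1]nonane | CC1=C(CCB2C3CCCC2CCC3)[C@@]2(C)CCCC(C)(C)[C@@H]2CC1 | intermediate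
19 | (2E)-3-({[tert-butyl(dimethyl)silyl]oxy}methyl)-5-[(4aS,8aS)-2,5,5,8a-tetramethyl-3,4,4a,5,6,7,8,8a-octahydronaphthalen-1-yl]pent-2-en-1-ol | CC1=C(CC/C(=C\CO)CO[Si](C)(C)C(C)(C)C)[C@@]2(C)CCCC(C)(C)[C@@H]2CC1 | intermediate
20 | (2E)-3-({[tert-butyl(dimethyl)silyl]oxy}methyl)-5-[(4aS,8aS)-2,5,5,8a-tetramethyl-3,4,4a,5,6,7,8,8a-octahydronaphthalen-1-yl]pent-2-enal | CC1=C(CC/C(=C\C=O)CO[Si](C)(C)C(C)(C)C)[C@@]2(C)CCCC(C)(C)[C@@H]2CC1 | intermediate
21 | 2-[(1E,3E)-4-({[tert-butyl(dimethyl)silyl]oxy}methyl)-6-[(4aS,8aS)-2,5,5,8a-tetramethyl-3,4,4a,5,6,7,8,8a-octahydronaphthalen-1-yl]hexa-1,3-dien-1-yl]-4,4,5,5-tetramethyl-1,3,2-dioxaborolane | CC1=C(CC/C(=C\C=C\B2OC(C)(C)C(C)(C)O2)CO[Si](C)(C)C(C)(C)C)[C@@]2(C)CCCC(C)(C)[C@@H]2CC1 | intermediate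
22 | 4-bromofuran-2(5H)-one | BrC1=CC(=O)OC1 | starting material
23 | 4-[(1E,3E)-4-({[tert-butyl(dimethyl)silyl]oxy}methyl)-6-[(4aS,8aS)-2,5,5,8a-tetramethyl-3,4,4a,5,6,7,8,8a-octahydronaphthalen-1-yl]hexa-1,3-dien-1-yl]furan-2(5H)-one | CC1=C(CC/C(=C\C=C\C2=CC(=O)OC2)CO[Si](C)(C)C(C)(C)C)[C@@]2(C)CCCC(C)(C)[C@@H]2CC1 | intermediate
24 | 4-[(1E,3E)-4-(hydroxymethyl)-6-[(4aS,8aS)-2,5,5,8a-tetramethyl-3,4,4a,5,6,7,8,8a-octahydronaphthalen-1-yl]hexa-1,3-dien-1-yl]furan-2(5H)-one (CNP0232848.5) | CC1=C(CC/C(=C\C=C\C2=CC(=O)OC2)CO)[C@@]2(C)CCCC(C)(C)[C@@H]2CC1 | target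

**Step count**

Total step count: 17 (steps 1–10 and 13–17 in the main line, steps 11–12 for the vinyl iodide).
Longest linear sequence: 15 steps (1–10, then 13–17).

**Steps most likely to fail**

Step 10 (ring-closing enyne metathesis). The ruthenium carbene may fail to engage the hindered alkyne at the quaternary propargylic centre, the reaction may stall after alkyne–ethylene cross-metathesis without ring closure, or closure may occur in the endo sense. The fallback closes ring B by an aldol condensation and sets out from aldehyde 8. Hydrolysis of the ketal (2 M aq. HCl, THF) should give the keto aldehyde 2-[(1R,2S)-1,3,3-trimethyl-2-(3-oxobutyl)cyclohexyl]acetaldehyde F1. Enamine-mediated intramolecular aldol condensation of the aldehyde α-carbon (C9) onto the methyl ketone (pyrrolidine, AcOH, benzene, reflux) should give the enal (4aS,8aS)-2,5,5,8a-tetramethyl-3,4,4a,5,6,7,8,8a-octahydronaphthalene-1-carbaldehyde F2. Wittig methylenation (Ph3PCH3Br, KOtBu, THF) then returns to the route at diene 13.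

Step 4 (Eschenmoser–Claisen rearrangement). Thermal elimination of the hindered allylic ketene aminal may compete with the [3,3] shift, and an incomplete pseudo-equatorial preference would give an E/Z mixture whose isomers carry opposite C10 configurations, eroding the chirality transfer. The fallback uses an anionic [2,3] shift at low temperature and sets out from alcohol 4. O-Alkylation (KH, 18-crown-6, Bu3SnCH2I, THF) should give the stannylmethyl ether tributyl({[(1R)-2-(2-methyl-1,3-dioxolan-2-yl)-1-(2,6,6-trimethylcyclohex-1-en-1-yl)ethyl]oxy}methyl)stannane F3. Tin–lithium exchange (n-BuLi, THF, −78 °C) triggers the Wittig–Still rearrangement to the homoallylic alcohol [(1S,2E)-1,3,3-trimethyl-2-[2-(2-methyl-1,3-dioxolan-2-yl)ethylidene]cyclohexyl]methanol F4. Hydroxyl-directed hydrogenation ([Ir(cod)(PCy3)(py)]PF6, H2, CH2Cl2) should give [(1S,2S)-1,3,3-trimethyl-2-[2-(2-methyl-1,3-dioxolan-2-yl)ethyl]cyclohexyl]methanol F5. Dess–Martin oxidation should give (1S,2S)-1,3,3-trimethyl-2-[2-(2-methyl-1,3-dioxolan-2-yl)ethyl]cyclohexane-1-carbaldehyde F6. Seyferth–Gilbert homologation with dimethyl (1-diazo-2-oxopropyl)phosphonate (K2CO3, MeOH) then returns to the route at alkyne 10.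

Step 7 (aldehyde to alkyne). The aldehyde may self-condense under the strong base before O-sulfonylation, and the syn-elimination from the (E)-alkenyl nonaflate next to the quaternary carbon may be incomplete. The fallback sets out from aldehyde 8. Deoxygenative dibromination ((PhO)3P, Br2, Et3N, CH2Cl2, −78 °C to rt) should give the geminal dibromide 2-{2-[(1S,2R)-2-(2,2-dibromoethyl)-2,6,6-trimethylcyclohexyl]ethyl}-2-methyl-1,3-dioxolane F7. Double dehydrobromination (LDA, 3.5 equiv, THF, −78 °C to 0 °C) then returns to the route at alkyne 10.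

**Further compounds**

F1 | step 10 | 2-[(1R,2S)-1,3,3-trimethyl-2-(3-oxobutyl)cyclohexyl]acetaldehyde | O=CC[C@@]1(C)CCCC(C)(C)[C@@H]1CCC(C)=O
F2 | step 10 | (4aS,8aS)-2,5,5,8a-tetramethyl-3,4,4a,5,6,7,8,8a-octahydronaphthalene-1-carbaldehyde | CC1=C(C=O)[C@@]2(C)CCCC(C)(C)[C@@H]2CC1
F3 | step 4 | tributyl({[(1R)-2-(2-methyl-1,3-dioxolan-2-yl)-1-(2,6,6-trimethylcyclohex-1-en-1-yl)ethyl]oxy}methyl)stannane | CCCC[Sn](CCCC)(CCCC)CO[C@H](CC1(C)OCCO1)C1=C(C)CCCC1(C)C
F4 | step 4 | [(1S,2E)-1,3,3-trimethyl-2-[2-(2-methyl-1,3-dioxolan-2-yl)ethylidene]cyclohexyl]methanol | OC[C@@]1(C)CCCC(C)(C)/C1=C\CC2(C)OCCO2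
F5 | step 4 | [(1S,2S)-1,3,3-trimethyl-2-[2-(2-methyl-1,3-dioxolan-2-yl)ethyl]cyclohexyl]methanol | OC[C@@]1(C)CCCC(C)(C)[C@@H]1CCC2(C)OCCO2
F6 | step 4 | (1S,2S)-1,3,3-trimethyl-2-[2-(2-methyl-1,3-dioxolan-2-yl)ethyl]cyclohexane-1-carbaldehyde | O=C[C@@]1(C)CCCC(C)(C)[C@@H]1CCC2(C)OCCO2
F7 | step 7 | 2-{2-[(1S,2R)-2-(2,2-dibromoethyl)-2,6,6-trimethylcyclohexyl]ethyl}-2-methyl-1,3-dioxolane | BrC(Br)C[C@@]1(C)CCCC(C)(C)[C@@H]1CCC2(C)OCCO2
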